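**Strategy.** Everything rests on the bond between ring-B carbon C9 and the oxymethylene carbon C11 (drimane numbering). C11 lies on the concave face of a cis-fused decalin, cis to the ring-A carbons C1 and C4, where an sp3 C9 is hard to reach. The bond is therefore made while C9 is trigonal. Stille coupling of a (coumarin-7-yloxy)methylstannane with the dienyl triflate of a carvone-derived cis-octalone joins the two halves at C9, the former enone carbonyl carbon flanked by quaternary C10 and methyl-bearing C8. Chromium-catalysed 1,4-hydrogenation should then place H-9 on the convex face and leave the C7=C8 alkene. (S)-Carvone supplies C5; C10 and the ring fusion are relayed from it.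

Key step: step 8

Remark: names use naphthalene locants (C1 = drimane C9, C2 = C8, C4a = C5, C5 = C4, C6 = C3, C8a = C10). The carbinol carbon made in step 4 (naphthalene C6) becomes the ketone in the last step, so its configuration is not controlled; it carries no descriptor in 7–10 and 14–16, and both epimers converge on 17.

**Step 1**
Reactants: 1 (S)-(+)-carvone
Product: 3 (5S,6R)-2-methyl-5-(prop-1-en-2-yl)-6-(prop-2-en-1-yl)cyclohex-2-en-1-one, via lithium enolate of carvone 2 (not isolated)
Conditions: LDA, THF, −78 °C; allyl bromide, −78 to 0 °C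
Reagents that add atoms: allyl bromide, C=CCBr
Why: Kinetic α′-deprotonation gives the cross-conjugated enolate, and enolate alkylation should put the allyl group mainly trans to the isopropenyl group; this centre is enolised again in step 2, so its configuration does not matter.

**Step 2**
Reactants: 3 (5S,6R)-6-allylcarvone
Product: 5 (5R,6S)-2,6-dimethyl-5-(prop-1-en-2-yl)-6-(prop-2-en-1-yl)cyclohex-2-en-1-one, via lithium enolate of allylcarvone 4 (not isolated)
Conditions: LDA, THF, −78 °C; MeI, DMPU, −78 to −20 °C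
Reagents that add atoms: iodomethane, CI
Why: Enolate alkylation of the tetrasubstituted enolate should occur anti to the neighbouring pseudoaxial isopropenyl group, so the quaternary centre forms with methyl trans and allyl cis to isopropenyl (1,2-induction from the bought stereocentre).

**Step 3**
Reactants: 5 (5R,6S)-6-allyl-6-methylcarvone
Product: 6 3-[(1S,6R)-1,3-dimethyl-2-oxo-6-(prop-1-en-2-yl)cyclohex-3-en-1-yl]propanal
Conditions: PdCl2(PhCN)2, CuCl2·2H2O, AgNO2 (all cat.), O2 (1 atm), t-BuOH/MeNO2, rt
Reagents that add atoms: dioxygen, O=O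
Why: The nitrite-modified, aldehyde-selective (anti-Markovnikov) Wacker oxidation should touch only the monosubstituted allyl alkene and leave the 1,1-disubstituted isopropenyl group and the enone alone.

**Step 4**
Reactants: 6 the keto aldehyde
Product: 7 (4aR,8aS)-6-hydroxy-2,5,5,8a-tetramethyl-4a,5,6,7,8,8a-hexahydronaphthalen-1(4H)-one (C6 epimers)
Conditions: Fe(acac)3 (cat.), PhSiH3, EtOH, 60 °C
Reagents that add atoms: none
Why: Mukaiyama-type hydrogen-atom transfer to the isopropenyl group gives a tertiary radical that should add 6-exo to the aldehyde (reductive radical alkene–carbonyl cyclisation), creating the gem-dimethyl carbon; the ring fusion must be cis because the two arms are cis on the ring.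

**Step 5**
Reactants: 7 the hydroxy enone
Product: 8 (4aR,8aS)-6-[(tert-butyldimethylsilyl)oxy]-2,5,5,8a-tetramethyl-4a,5,6,7,8,8a-hexahydronaphthalen-1(4H)-one
Conditions: TBSOTf, 2,6-lutidine, CH2Cl2, −78 to 0 °C
Reagents that add atoms: tert-butyldimethylsilyl trifluoromethanesulfonate, CC(C)(C)[Si](C)(C)OS(=O)(=O)C(F)(F)F
Why: Silyl triflate silylation should protect the hindered secondary alcohol next to the gem-dimethyl carbon, so that only the enone can be enolised in step 6.

**Step 6**
Reactants: 8 the silyl ether enone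
Product: 10 (4aR,8aS)-6-[(tert-butyldimethylsilyl)oxy]-2,5,5,8a-tetramethyl-4a,5,6,7,8,8a-hexahydronaphthalen-1-yl trifluoromethanesulfonate, via potassium dienolate 9 (not isolated)
Conditions: KHMDS, THF, −78 °C; PhNTf2, −78 to 0 °C
Reagents that add atoms: N-phenylbis(trifluoromethanesulfonimide), O=S(=O)(N(c1ccccc1)S(=O)(=O)C(F)(F)F)C(F)(F)F
Why: The enone has no α′-hydrogen (C8a is quaternary), so only γ-deprotonation at C4 is possible; O-sulfonylation of the extended dienolate should give the 2-triflyloxy-1,3-diene (dienyl triflate formation).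

**Step 7**
Reactants: 11 umbelliferone (7-hydroxy-2H-chromen-2-one); 12 tributyl(iodomethyl)stannane
Product: 13 tributyl{[(2-oxo-2H-chromen-7-yl)oxy]methyl}stannane
Conditions: K2CO3, DMF, rt
Reagents that add atoms: none
Why: Williamson etherification of the acidic phenol with the primary α-stannyl iodide should proceed under mild carbonate conditions that leave the lactone intact.

**Step 8**
Reactants: 10 the dienyl triflate; 13 the (aryloxymethyl)stannane
Product: 14 7-{[(4aS,8aS)-6-[(tert-butyldimethylsilyl)oxy]-2,5,5,8a-tetramethyl-4a,5,6,7,8,8a-hexahydronaphthalen-1-yl]methoxy}-2H-chromen-2-one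
Conditions: Pd2(dba)3 (cat.), AsPh3, CuI (cat.), LiCl, NMP, 60 °C
Reagents that add atoms: none
Why: Stille cross-coupling: Pd(0) inserts into the C1–OTf bond of 10 (drimane C9), the oxygen-activated CH2OAr group of 13 is transmetallated (CuI/LiCl-assisted, faster than butyl), and reductive elimination forms the C(sp2)–C(sp3) bond that unites the decalin with the coumarin ether. The closest known reaction type is the Stille coupling of (hydroxymethyl)- and (alkoxymethyl)tributylstannanes with hindered alkenyl triflates. No ring is closed and no stereocentre is created, and that is the point: because C1 stays trigonal, the aryloxymethyl group never has to approach the concave face next to the quaternary centre, and its final orientation is decided in step 9. The step needs selective transfer of CH2OAr over butyl and survival of the coumarin lactone, both served by neutral conditions. The new allylic aryl ether sits on a tetrasubstituted alkene, a poor ligand for Pd(0), so ionisation of the C–O bond should not compete.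

**Step 9**
Reactants: 14 the coupled diene
Product: 15 7-{[(1R,4aS,8aS)-6-[(tert-butyldimethylsilyl)oxy]-2,5,5,8a-tetramethyl-1,4,4a,5,6,7,8,8a-octahydronaphthalen-1-yl]methoxy}-2H-chromen-2-one
Conditions: (η6-naphthalene)Cr(CO)3 (cat.), H2 (4 atm), THF, 45 °C
Reagents that add atoms: none
Why: Arene–Cr(CO)3-catalysed 1,4-hydrogenation of the cisoid cyclohexa-1,3-diene should bind chromium on the convex face (the face of 4a-H and 8a-CH3, away from ring A) and deliver both hydrogens to C1 and C4 from that face, so H-1 ends cis to 8a-CH3 (1R), the CH2OAr group is pushed to the concave face, and only the C2=C3 alkene remains.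

**Step 10**
Reactants: 15 the silyl ether
Product: 16 7-{[(1R,4aS,8aS)-6-hydroxy-2,5,5,8a-tetramethyl-1,4,4a,5,6,7,8,8a-octahydronaphthalen-1-yl]methoxy}-2H-chromen-2-one
Conditions: HF·pyridine, pyridine/THF, 0 °C to rt
Reagents that add atoms: none
Why: Fluoride-mediated desilylation under buffered acidic conditions should free the alcohol without opening the lactone or moving the trisubstituted alkene.

**Step 11**
Reactants: 16 the alcohol
Product: 17 7-{[(1R,4aS,8aS)-2,5,5,8a-tetramethyl-6-oxo-1,4,4a,5,6,7,8,8a-octahydronaphthalen-1-yl]methoxy}-2H-chromen-2-one (target)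
Conditions: Dess–Martin periodinane, CH2Cl2, rt
Reagents that add atoms: none
Why: Dess–Martin oxidation of the secondary alcohol (both epimers) should give the ketone under neutral conditions with no epimerisable centre next to it (C5 is quaternary).

**Compound list**
1 | (S)-(+)-carvone, (5S)-2-methyl-5-(prop-1-en-2-yl)cyclohex-2-en-1-one | CC1=CC[C@@H](CC1=O)C(C)=C | starting material
2 | lithium enolate of carvone (cross-conjugated) | CC1=CC[C@H](C(C)=C)C=C1[O-].[Li+] | intermediate
3 | (5S,6R)-2-methyl-5-(prop-1-en-2-yl)-6-(prop-2-en-1-yl)cyclohex-2-en-1-one | CC1=CC[C@H](C(C)=C)[C@@H](CC=C)C1=O | intermediate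
4 | lithium enolate of 6-allylcarvone | CC1=CC[C@H](C(C)=C)C(CC=C)=C1[O-].[Li+] | intermediate
5 | (5R,6S)-2,6-dimethyl-5-(prop-1-en-2-yl)-6-(prop-2-en-1-yl)cyclohex-2-en-1-one | CC1=CC[C@H](C(C)=C)[C@](C)(CC=C)C1=O | intermediate
6 | 3-[(1S,6R)-1,3-dimethyl-2-oxo-6-(prop-1-en-2-yl)cyclohex-3-en-1-yl]propanal | CC1=CC[C@H](C(C)=C)[C@](C)(CCC=O)C1=O | intermediate
7 | (4aR,8aS)-6-hydroxy-2,5,5,8a-tetramethyl-4a,5,6,7,8,8a-hexahydronaphthalen-1(4H)-one (C6 epimers) | CC1=CC[C@@H]2C(C)(C)C(O)CC[C@]2(C)C1=O | intermediate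
8 | (4aR,8aS)-6-[(tert-butyldimethylsilyl)oxy]-2,5,5,8a-tetramethyl-4a,5,6,7,8,8a-hexahydronaphthalen-1(4H)-one | CC1=CC[C@@H]2C(C)(C)C(O[Si](C)(C)C(C)(C)C)CC[C@]2(C)C1=O | intermediate
9 | potassium dienolate of 8 | CC=1C=C[C@@H]2C(C)(C)C(O[Si](C)(C)C(C)(C)C)CC[C@]2(C)C=1[O-].[K+] | intermediate
10 | (4aR,8aS)-6-[(tert-butyldimethylsilyl)oxy]-2,5,5,8a-tetramethyl-4a,5,6,7,8,8a-hexahydronaphthalen-1-yl trifluoromethanesulfonate | CC=1C=C[C@@H]2C(C)(C)C(O[Si](C)(C)C(C)(C)C)CC[C@]2(C)C=1OS(=O)(=O)C(F)(F)F | intermediate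
11 | umbelliferone, 7-hydroxy-2H-chromen-2-one | Oc1ccc2ccc(=O)oc2c1 | starting material
12 | tributyl(iodomethyl)stannane | CCCC[Sn](CCCC)(CCCC)CI | starting material
13 | tributyl{[(2-oxo-2H-chromen-7-yl)oxy]methyl}stannane | CCCC[Sn](CCCC)(CCCC)COc1ccc2ccc(=O)oc2c1 | intermediate
14 | 7-{[(4aS,8aS)-6-[(tert-butyldimethylsilyl)oxy]-2,5,5,8a-tetramethyl-4a,5,6,7,8,8a-hexahydronaphthalen-1-yl]methoxy}-2H-chromen-2-one | CC=1C=C[C@@H]2C(C)(C)C(O[Si](C)(C)C(C)(C)C)CC[C@]2(C)C=1COc1ccc2ccc(=O)oc2c1 | intermediate
15 | 7-{[(1R,4aS,8aS)-6-[(tert-butyldimethylsilyl)oxy]-2,5,5,8a-tetramethyl-1,4,4a,5,6,7,8,8a-octahydronaphthalen-1-yl]methoxy}-2H-chromen-2-one | CC1=CC[C@@H]2C(C)(C)C(O[Si](C)(C)C(C)(C)C)CC[C@]2(C)[C@@H]1COc1ccc2ccc(=O)oc2c1 | intermediate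
16 | 7-{[(1R,4aS,8aS)-6-hydroxy-2,5,5,8a-tetramethyl-1,4,4a,5,6,7,8,8a-octahydronaphthalen-1-yl]methoxy}-2H-chromen-2-one | CC1=CC[C@@H]2C(C)(C)C(O)CC[C@]2(C)[C@@H]1COc1ccc2ccc(=O)oc2c1 | intermediate
17 | 7-{[(1R,4aS,8aS)-2,5,5,8a-tetramethyl-6-oxo-1,4,4a,5,6,7,8,8a-octahydronaphthalen-1-yl]methoxy}-2H-chromen-2-one | CC1=CC[C@@H]2C(C)(C)C(=O)CC[C@]2(C)[C@@H]1COc1ccc2ccc(=O)oc2c1 | target

**Totals.** Total step count: 11. Longest linear sequence: 10 steps (steps 1–6 and 8–11, from carvone).

**Steps most likely to fail**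

Step 8 (Stille coupling). Transmetallation of the sp3 stannane to the hindered alkenyl–palladium centre may be too slow, so that butyl transfer, protodestannylation or hydrolysis of the triflate take over. The fallback makes the C–C bond first and the C–O bond second. Setting out from 10, Stille coupling with the smaller tributyl(hydroxymethyl)stannane (Pd(PPh3)4, LiCl, dioxane, 90 °C) should give [(4aS,8aS)-6-[(tert-butyldimethylsilyl)oxy]-2,5,5,8a-tetramethyl-4a,5,6,7,8,8a-hexahydronaphthalen-1-yl]methanol F1. Mitsunobu etherification of this primary alcohol with 11 (PPh3, DIAD, THF) comes back to the route at 14.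

Step 9 (1,4-hydrogenation). Hydrogen transfer to the fully substituted diene terminus may be sluggish, the catalyst may be lost by arene exchange with the coumarin, or the two faces may not be distinguished cleanly. The fallback sets C1 by deconjugative protonation before the coumarin is attached. From 10, palladium-catalysed methoxycarbonylation (CO, MeOH, Pd(OAc)2, dppp, Et3N, DMF) should give methyl (4aS,8aS)-6-[(tert-butyldimethylsilyl)oxy]-2,5,5,8a-tetramethyl-4a,5,6,7,8,8a-hexahydronaphthalene-1-carboxylate F2. 1,6-Reduction with SmI2 and t-BuOH (THF/DMPU, −78 °C) generates the extended dienolate, whose kinetic α-protonation from the convex face should give methyl (1R,4aS,8aS)-6-[(tert-butyldimethylsilyl)oxy]-2,5,5,8a-tetramethyl-1,4,4a,5,6,7,8,8a-octahydronaphthalene-1-carboxylate F3. LiAlH4 reduction gives [(1R,4aS,8aS)-6-[(tert-butyldimethylsilyl)oxy]-2,5,5,8a-tetramethyl-1,4,4a,5,6,7,8,8a-octahydronaphthalen-1-yl]methanol F4, and Mitsunobu etherification with 11 comes back to the route at 15.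

Step 4 (radical ring closure). The tertiary radical or the aldehyde may be reduced before the ring closes, or the addition to the carbonyl may revert. The fallback uses a nitrile as an irreversible radical acceptor. From 6, iodine in aqueous ammonia/THF should give 3-[(1S,6R)-1,3-dimethyl-2-oxo-6-(prop-1-en-2-yl)cyclohex-3-en-1-yl]propanenitrile F5. The same iron hydride conditions, followed by aqueous acid to hydrolyse the cyclic imine, should give (4aR,8aS)-2,5,5,8a-tetramethyl-4a,7,8,8a-tetrahydronaphthalene-1,6(4H,5H)-dione F6. NaBH4 at low temperature (MeOH/CH2Cl2) should reduce the saturated ketone in preference to the hindered enone and comes back to the route at 7.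

**Further compounds**
F1 | step 8 | [(4aS,8aS)-6-[(tert-butyldimethylsilyl)oxy]-2,5,5,8a-tetramethyl-4a,5,6,7,8,8a-hexahydronaphthalen-1-yl]methanol | CC=1C=C[C@@H]2C(C)(C)C(O[Si](C)(C)C(C)(C)C)CC[C@]2(C)C=1CO
F2 | step 9 | methyl (4aS,8aS)-6-[(tert-butyldimethylsilyl)oxy]-2,5,5,8a-tetramethyl-4a,5,6,7,8,8a-hexahydronaphthalene-1-carboxylate | CC=1C=C[C@@H]2C(C)(C)C(O[Si](C)(C)C(C)(C)C)CC[C@]2(C)C=1C(=O)OC
F3 | step 9 | methyl (1R,4aS,8aS)-6-[(tert-butyldimethylsilyl)oxy]-2,5,5,8a-tetramethyl-1,4,4a,5,6,7,8,8a-octahydronaphthalene-1-carboxylate | CC1=CC[C@@H]2C(C)(C)C(O[Si](C)(C)C(C)(C)C)CC[C@]2(C)[C@@H]1C(=O)OC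
F4 | step 9 | [(1R,4aS,8aS)-6-[(tert-butyldimethylsilyl)oxy]-2,5,5,8a-tetramethyl-1,4,4a,5,6,7,8,8a-octahydronaphthalen-1-yl]methanol | CC1=CC[C@@H]2C(C)(C)C(O[Si](C)(C)C(C)(C)C)CC[C@]2(C)[C@@H]1CO
F5 | step 4 | 3-[(1S,6R)-1,3-dimethyl-2-oxo-6-(prop-1-en-2-yl)cyclohex-3-en-1-yl]propanenitrile | CC1=CC[C@H](C(C)=C)[C@](C)(CCC#N)C1=O
F6 | step 4 | (4aR,8aS)-2,5,5,8a-tetramethyl-4a,7,8,8a-tetrahydronaphthalene-1,6(4H,5H)-dione | CC1=CC[C@@H]2C(C)(C)C(=O)CC[C@]2(C)C1=O
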